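**Retrosynthetic overview**
- The target is cut at the C5–O aryl ether: trans opening of a 5,6-epoxide on the tetrahydrochromone (upper unit) by the 6-OH of a 7-O-allyl 6,7-dihydroxy-2-(2-phenylethyl)chromone (lower unit), then desilylation and deallylation.
- The epoxide comes from hydroxyl-directed epoxidation of a 7,8-trans-dioxygenated 7,8-dihydrochromone, whose carbocycle is closed by ring-closing metathesis (last ring of the upper unit).
- The metathesis diene comes from the key C7–C8 bond formation: asymmetric (Z)-γ-alkoxyallylboration of a 3-vinyl-4-pyranone-2-carbaldehyde, which sets C7 and C8 together.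
- That aldehyde comes from kojic acid (pyranone ring bought): olefination/hydrogenation for the phenethyl arm, formaldehyde aldol for C8, enol triflate/Stille coupling for the vinyl group (C5).
- The lower unit comes from Claisen condensation of 2'-hydroxy-4',5'-dimethoxyacetophenone with ethyl 3-phenylpropanoate, cyclodehydration (its pyranone ring), demethylation and selective 7-O-allylation.

Assumption: all reagents named, including (−)-Ipc2BOMe (made from (+)-α-pinene) and allyl methoxymethyl ether, are bought; chromone numbering is used for both units. The route is a plan on paper, not run experimentally.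

**Upper unit**

Step 1
Reactants: 1 kojic acid (5-hydroxy-2-(hydroxymethyl)-4H-pyran-4-one); 2 benzyl chloride
Product: 3 5-(benzyloxy)-2-(hydroxymethyl)-4H-pyran-4-one
Conditions: NaOH (1.1 eq), MeOH/H2O, reflux
Reagents that add atoms: benzyl chloride, ClCc1ccccc1
Why: Williamson etherification; aqueous NaOH deprotonates only the acidic enolic 5-OH, so the primary alcohol stays free.

Step 2
Reactants: 3
Product: 4 5-(benzyloxy)-4-oxo-4H-pyran-2-carbaldehyde
Conditions: Dess–Martin periodinane (1.2 eq), CH2Cl2, rt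
Reagents that add atoms: none
Why: Dess–Martin oxidation stops at the aldehyde under neutral conditions that spare the benzyl ether and the base-sensitive pyranone.

Step 3
Reactants: 4; 5 diethyl benzylphosphonate
Product: 6 5-(benzyloxy)-2-[(E)-2-phenylethenyl]-4H-pyran-4-one
Conditions: NaH, THF, 0 °C → rt
Reagents that add atoms: diethyl benzylphosphonate, CCOP(=O)(Cc1ccccc1)OCC
Why: Horner–Wadsworth–Emmons olefination of the electron-poor aldehyde gives the (E)-styryl pyranone; the geometry is irrelevant because the alkene is hydrogenated next.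

Step 4
Reactants: 6
Product: 7 5-hydroxy-2-(2-phenylethyl)-4H-pyran-4-one
Conditions: H2 (1 atm), 10% Pd/C, EtOAc/MeOH, rt
Reagents that add atoms: none
Why: Catalytic hydrogenation saturates the styryl C=C and hydrogenolyses the O-benzyl group in one operation, while the vinylogous-ester pyranone ring is not reduced at 1 atm.

Step 5
Reactants: 7; 8 formaldehyde
Product: 9 3-hydroxy-2-(hydroxymethyl)-6-(2-phenylethyl)-4H-pyran-4-one
Conditions: 37% aq. CH2O, NaOH (1.1 eq), H2O/MeOH, rt; then HCl to pH 5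
Reagents that add atoms: formaldehyde, C=O
Why: Aldol-type hydroxymethylation of the 3-hydroxy-4-pyranone enolate occurs only at the free carbon next to the enolic OH, as with kojic acid and allomaltol, and installs the future C8.

Step 6
Reactants: 9; 10 N-phenyl-bis(trifluoromethanesulfonimide)
Product: 11 2-(hydroxymethyl)-4-oxo-6-(2-phenylethyl)-4H-pyran-3-yl trifluoromethanesulfonate
Conditions: PhNTf2 (1.05 eq), Et3N, DMF, 0 °C → rt
Reagents that add atoms: N-phenyl-bis(trifluoromethanesulfonimide), O=S(=O)(N(c1ccccc1)S(=O)(=O)C(F)(F)F)C(F)(F)F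
Why: Chemoselective triflation; the mild triflyl donor reacts with the acidic enol (as its ammonium enolate) but not with the neutral primary alcohol.

Step 7
Reactants: 11; 12 tributyl(vinyl)stannane
Product: 13 3-ethenyl-2-(hydroxymethyl)-6-(2-phenylethyl)-4H-pyran-4-one
Conditions: Pd(PPh3)4 (5 mol%), LiCl (3 eq), 1,4-dioxane, 90 °C
Reagents that add atoms: tributyl(vinyl)stannane, C=C[Sn](CCCC)(CCCC)CCCC
Why: Stille coupling; zerovalent palladium inserts readily into the electron-poor enol triflate and LiCl assists transmetalation, installing the vinyl group that becomes C5 with the free CH2OH tolerated.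

Step 8
Reactants: 13
Product: 14 3-ethenyl-4-oxo-6-(2-phenylethyl)-4H-pyran-2-carbaldehyde
Conditions: Dess–Martin periodinane (1.2 eq), CH2Cl2, 0 °C → rt; used crude
Reagents that add atoms: none
Why: Dess–Martin oxidation of the activated primary alcohol gives the aldehyde (future C8) without touching the vinyl group.

Step 9
Reactants: 14; 15 allyl methoxymethyl ether (3-(methoxymethoxy)prop-1-ene)
Product: 17 3-ethenyl-2-[(1S,2R)-1-hydroxy-2-(methoxymethoxy)but-3-en-1-yl]-6-(2-phenylethyl)-4H-pyran-4-one, via diisopinocampheylborinate 16 (not isolated)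
Conditions: 15, s-BuLi, THF, −78 °C; (−)-Ipc2BOMe, −78 °C; BF3·OEt2; then 14, −78 °C, 3 h; then 30% H2O2, pH 7 phosphate buffer, 0 °C
Reagents that add atoms: allyl methoxymethyl ether, C=CCOCOC
Why: Brown asymmetric (Z)-γ-alkoxyallylboration (carbonyl allylation): the chair transition state turns the Z geometry into the syn (threo) 1,2-diol pattern, and the isopinocampheyl groups derived from (+)-α-pinene direct attack to the Si face of the aldehyde, setting C8 (S) and C7 (R) as the C7–C8 bond forms.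

Step 10
Reactants: 17; 18 tert-butyldimethylsilyl chloride
Product: 19 2-[(1S,2R)-1-[(tert-butyldimethylsilyl)oxy]-2-(methoxymethoxy)but-3-en-1-yl]-3-ethenyl-6-(2-phenylethyl)-4H-pyran-4-one
Conditions: TBSCl (2 eq), imidazole (4 eq), DMAP (cat.), DMF, 40 °C
Reagents that add atoms: tert-butyldimethylsilyl chloride, CC(C)(C)[Si](C)(C)Cl
Why: Silylation of the only free hydroxyl masks O8 with a bulky group that later shields one face of the ring and keeps O8 from acting as a nucleophile.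

Step 11
Reactants: 19
Product: 21 2-[(1S,2R)-1-[(tert-butyldimethylsilyl)oxy]-2-hydroxybut-3-en-1-yl]-3-ethenyl-6-(2-phenylethyl)-4H-pyran-4-one, via O-bromomethyl ether 20 (not isolated)
Conditions: Me2BBr (3 eq), CH2Cl2, −78 °C; then sat. NaHCO3/THF, 0 °C
Reagents that add atoms: none
Why: Lewis-acid acetal cleavage; Me2BBr converts the MOM ether into a bromomethyl ether that is hydrolysed on work-up, while the secondary TBS ether survives at −78 °C and no stereocenter is touched.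

Step 12
Reactants: 21
Product: 22 (7R,8S)-8-[(tert-butyldimethylsilyl)oxy]-7-hydroxy-2-(2-phenylethyl)-7,8-dihydro-4H-chromen-4-one (7,8-trans)
Conditions: second-generation Grubbs catalyst (H2IMes)(PCy3)Cl2Ru=CHPh (5 mol%), 1,4-benzoquinone (10 mol%), CH2Cl2 (5 mM), 40 °C
Reagents that add atoms: none
Why: Ring-closing metathesis of the two terminal vinyl groups closes the six-membered carbocycle with loss of ethylene; benzoquinone suppresses isomerisation of the allylic alcohol.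

Step 13
Reactants: 22; 23 3-chloroperoxybenzoic acid (mCPBA)
Product: 24 (5R,6S,7R,8S)-8-[(tert-butyldimethylsilyl)oxy]-5,6-epoxy-7-hydroxy-2-(2-phenylethyl)-5,6,7,8-tetrahydro-4H-chromen-4-one (epoxide cis to 7-OH, trans to 8-OTBS)
Conditions: mCPBA (1.5 eq), CH2Cl2/pH 8 phosphate buffer, 0 °C → rt
Reagents that add atoms: 3-chloroperoxybenzoic acid, OOC(=O)c1cccc(Cl)c1
Why: Henbest hydroxyl-directed epoxidation; the allylic 7-OH hydrogen-bonds the peracid and delivers oxygen to its own face while the 8-OTBS group blocks the other, the same sense seen for arene trans-dihydrodiols, setting C5 and C6.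

**Lower unit**

Step 14
Reactants: 25 1-(2-hydroxy-4,5-dimethoxyphenyl)ethan-1-one; 26 ethyl 3-phenylpropanoate
Product: 27 1-(2-hydroxy-4,5-dimethoxyphenyl)-5-phenylpentane-1,3-dione
Conditions: NaH (4 eq), THF, reflux; then 1 M HCl
Reagents that add atoms: ethyl 3-phenylpropanoate, CCOC(=O)CCc1ccccc1
Why: Intermolecular Claisen condensation; the phenoxide/enolate dianion of the acetophenone acylates on carbon with the ester and the stable diketone enolate drives the equilibrium.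

Step 15
Reactants: 27
Product: 28 6,7-dimethoxy-2-(2-phenylethyl)-4H-chromen-4-one
Conditions: conc. HCl (cat.), AcOH, 100 °C
Reagents that add atoms: none
Why: Acid-catalysed cyclodehydration of the 2-hydroxyaryl 1,3-diketone closes the pyranone ring of the lower chromone.

Step 16
Reactants: 28
Product: 29 6,7-dihydroxy-2-(2-phenylethyl)-4H-chromen-4-one
Conditions: BBr3 (4 eq), CH2Cl2, −78 °C → rt; then H2O
Reagents that add atoms: none
Why: BBr3 cleaves both aryl methyl ethers; the chromone and the phenethyl chain are inert.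

Step 17
Reactants: 29; 30 allyl bromide
Product: 31 7-(allyloxy)-6-hydroxy-2-(2-phenylethyl)-4H-chromen-4-one
Conditions: allyl bromide (1.05 eq), K2CO3 (1.0 eq), DMF, rt
Reagents that add atoms: allyl bromide, C=CCBr
Why: Selective Williamson alkylation; the 7-OH, para to the chromone carbonyl, is the more acidic phenol and is alkylated first with one equivalent of base, leaving the 6-OH as the later nucleophile (regiochemistry to be confirmed by NOE/HMBC).

**Union and end game**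

Step 18
Reactants: 24; 31
Product: 32 (5S,6S,7R,8S)-5-{[7-(allyloxy)-4-oxo-2-(2-phenylethyl)-4H-chromen-6-yl]oxy}-8-[(tert-butyldimethylsilyl)oxy]-6,7-dihydroxy-2-(2-phenylethyl)-5,6,7,8-tetrahydro-4H-chromen-4-one
Conditions: 31 (1.5 eq), Cs2CO3 (1.0 eq), DMF, 60 °C
Reagents that add atoms: 7-(allyloxy)-6-hydroxy-2-(2-phenylethyl)-4H-chromen-4-one, O=c1cc(CCc2ccccc2)oc2cc(OCC=C)c(O)cc12
Why: Base-mediated SN2 epoxide opening (trans-diaxial, Fürst–Plattner); the phenoxide attacks the pyranone-activated C5 with inversion, not C6, which is deactivated by the adjacent oxygenated C7, so the aryl ether ends trans to the 6-OH (C5 S).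

Step 19
Reactants: 32
Product: 33 (5S,6S,7R,8S)-5-{[7-(allyloxy)-4-oxo-2-(2-phenylethyl)-4H-chromen-6-yl]oxy}-6,7,8-trihydroxy-2-(2-phenylethyl)-5,6,7,8-tetrahydro-4H-chromen-4-one
Conditions: HF·pyridine, THF/pyridine, 0 °C → rt
Reagents that add atoms: none
Why: Fluoride-driven desilylation under buffered conditions removes the TBS group wherever it sits, without ionising the C5 aryl ether or opening the pyranones.

Step 20
Reactants: 33
Product: 34 (5S,6S,7R,8S)-6,7,8-trihydroxy-5-{[7-hydroxy-4-oxo-2-(2-phenylethyl)-4H-chromen-6-yl]oxy}-2-(2-phenylethyl)-5,6,7,8-tetrahydro-4H-chromen-4-one (CNP0248258.1)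
Conditions: Pd(PPh3)4 (5 mol%), morpholine (10 eq), THF, rt
Reagents that add atoms: none
Why: Tsuji–Trost deallylation; zerovalent palladium ionises only the allyl aryl ether to a π-allyl complex that morpholine traps, under neutral conditions that leave the C5–O aryl ether and all four stereocenters untouched.

**Compound list**

1 | kojic acid, 5-hydroxy-2-(hydroxymethyl)-4H-pyran-4-one | O=c1cc(CO)occ1O | starting material
2 | benzyl chloride | ClCc1ccccc1 | starting material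
3 | 5-(benzyloxy)-2-(hydroxymethyl)-4H-pyran-4-one | O=c1cc(CO)occ1OCc1ccccc1 | intermediate
4 | 5-(benzyloxy)-4-oxo-4H-pyran-2-carbaldehyde | O=Cc1cc(=O)c(OCc2ccccc2)co1 | intermediate
5 | diethyl benzylphosphonate | CCOP(=O)(Cc1ccccc1)OCC | starting material
6 | 5-(benzyloxy)-2-[(E)-2-phenylethenyl]-4H-pyran-4-one | O=c1cc(/C=C/c2ccccc2)occ1OCc1ccccc1 | intermediate
7 | 5-hydroxy-2-(2-phenylethyl)-4H-pyran-4-one | O=c1cc(CCc2ccccc2)occ1O | intermediate
8 | formaldehyde | C=O | starting material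
9 | 3-hydroxy-2-(hydroxymethyl)-6-(2-phenylethyl)-4H-pyran-4-one | O=c1cc(CCc2ccccc2)oc(CO)c1O | intermediate
10 | N-phenyl-bis(trifluoromethanesulfonimide) | O=S(=O)(N(c1ccccc1)S(=O)(=O)C(F)(F)F)C(F)(F)F | starting material
11 | 2-(hydroxymethyl)-4-oxo-6-(2-phenylethyl)-4H-pyran-3-yl trifluoromethanesulfonate | O=c1cc(CCc2ccccc2)oc(CO)c1OS(=O)(=O)C(F)(F)F | intermediate
12 | tributyl(vinyl)stannane | C=C[Sn](CCCC)(CCCC)CCCC | starting material
13 | 3-ethenyl-2-(hydroxymethyl)-6-(2-phenylethyl)-4H-pyran-4-one | O=c1cc(CCc2ccccc2)oc(CO)c1C=C | intermediate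
14 | 3-ethenyl-4-oxo-6-(2-phenylethyl)-4H-pyran-2-carbaldehyde | O=Cc1oc(CCc2ccccc2)cc(=O)c1C=C | intermediate
15 | allyl methoxymethyl ether | C=CCOCOC | starting material
16 | O-diisopinocampheylboryl derivative of 17 | O=c1cc(CCc2ccccc2)oc([C@@H](OB([C@@H]2C[C@@H]3C[C@H]([C@H]2C)C3(C)C)[C@@H]2C[C@@H]3C[C@H]([C@H]2C)C3(C)C)[C@H](OCOC)C=C)c1C=C | intermediate (not isolated)
17 | 3-ethenyl-2-[(1S,2R)-1-hydroxy-2-(methoxymethoxy)but-3-en-1-yl]-6-(2-phenylethyl)-4H-pyran-4-one | O=c1cc(CCc2ccccc2)oc([C@@H](O)[C@H](OCOC)C=C)c1C=C | intermediate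
18 | tert-butyldimethylsilyl chloride | CC(C)(C)[Si](C)(C)Cl | starting material
19 | 2-[(1S,2R)-1-[(tert-butyldimethylsilyl)oxy]-2-(methoxymethoxy)but-3-en-1-yl]-3-ethenyl-6-(2-phenylethyl)-4H-pyran-4-one | O=c1cc(CCc2ccccc2)oc([C@@H](O[Si](C)(C)C(C)(C)C)[C@H](OCOC)C=C)c1C=C | intermediate
20 | 2-[(1S,2R)-2-(bromomethoxy)-1-[(tert-butyldimethylsilyl)oxy]but-3-en-1-yl]-3-ethenyl-6-(2-phenylethyl)-4H-pyran-4-one | O=c1cc(CCc2ccccc2)oc([C@@H](O[Si](C)(C)C(C)(C)C)[C@H](OCBr)C=C)c1C=C | intermediate (not isolated)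
21 | 2-[(1S,2R)-1-[(tert-butyldimethylsilyl)oxy]-2-hydroxybut-3-en-1-yl]-3-ethenyl-6-(2-phenylethyl)-4H-pyran-4-one | O=c1cc(CCc2ccccc2)oc([C@@H](O[Si](C)(C)C(C)(C)C)[C@H](O)C=C)c1C=C | intermediate
22 | (7R,8S)-8-[(tert-butyldimethylsilyl)oxy]-7-hydroxy-2-(2-phenylethyl)-7,8-dihydro-4H-chromen-4-one | O=c1cc(CCc2ccccc2)oc2c1C=C[C@@H](O)[C@@H]2O[Si](C)(C)C(C)(C)C | intermediate
23 | 3-chloroperoxybenzoic acid | OOC(=O)c1cccc(Cl)c1 | starting material
24 | (5R,6S,7R,8S)-8-[(tert-butyldimethylsilyl)oxy]-5,6-epoxy-7-hydroxy-2-(2-phenylethyl)-5,6,7,8-tetrahydro-4H-chromen-4-one | O=c1cc(CCc2ccccc2)oc2c1[C@H]3O[C@H]3[C@@H](O)[C@@H]2O[Si](C)(C)C(C)(C)C | intermediate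
25 | 1-(2-hydroxy-4,5-dimethoxyphenyl)ethan-1-one | CC(=O)c1cc(OC)c(OC)cc1O | starting material
26 | ethyl 3-phenylpropanoate | CCOC(=O)CCc1ccccc1 | starting material
27 | 1-(2-hydroxy-4,5-dimethoxyphenyl)-5-phenylpentane-1,3-dione | O=C(CC(=O)CCc1ccccc1)c1cc(OC)c(OC)cc1O | intermediate
28 | 6,7-dimethoxy-2-(2-phenylethyl)-4H-chromen-4-one | COc1cc2oc(CCc3ccccc3)cc(=O)c2cc1OC | intermediate
29 | 6,7-dihydroxy-2-(2-phenylethyl)-4H-chromen-4-one | O=c1cc(CCc2ccccc2)oc2cc(O)c(O)cc12 | intermediate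
30 | allyl bromide | C=CCBr | starting material
31 | 7-(allyloxy)-6-hydroxy-2-(2-phenylethyl)-4H-chromen-4-one | O=c1cc(CCc2ccccc2)oc2cc(OCC=C)c(O)cc12 | intermediate
32 | (5S,6S,7R,8S)-5-{[7-(allyloxy)-4-oxo-2-(2-phenylethyl)-4H-chromen-6-yl]oxy}-8-[(tert-butyldimethylsilyl)oxy]-6,7-dihydroxy-2-(2-phenylethyl)-5,6,7,8-tetrahydro-4H-chromen-4-one | O=c1cc(CCc2ccccc2)oc2c1[C@H](Oc1cc3c(=O)cc(CCc4ccccc4)oc3cc1OCC=C)[C@@H](O)[C@@H](O)[C@@H]2O[Si](C)(C)C(C)(C)C | intermediate
33 | (5S,6S,7R,8S)-5-{[7-(allyloxy)-4-oxo-2-(2-phenylethyl)-4H-chromen-6-yl]oxy}-6,7,8-trihydroxy-2-(2-phenylethyl)-5,6,7,8-tetrahydro-4H-chromen-4-one | O=c1cc(CCc2ccccc2)oc2c1[C@H](Oc1cc3c(=O)cc(CCc4ccccc4)oc3cc1OCC=C)[C@@H](O)[C@@H](O)[C@@H]2O | intermediate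
34 | (5S,6S,7R,8S)-6,7,8-trihydroxy-5-{[7-hydroxy-4-oxo-2-(2-phenylethyl)-4H-chromen-6-yl]oxy}-2-(2-phenylethyl)-5,6,7,8-tetrahydro-4H-chromen-4-one | O=c1cc(CCc2ccccc2)oc2c1[C@H](Oc1cc3c(=O)cc(CCc4ccccc4)oc3cc1O)[C@@H](O)[C@@H](O)[C@@H]2O | target

**Step count**
Total: 20 steps. Longest linear sequence: 16 steps (steps 1–13, then 18–20, from kojic acid); the lower unit takes 4 steps (14–17).

**Three steps most likely to fail, with fallbacks**

Step 18 (epoxide opening by a hindered, weakly nucleophilic phenoxide; risks are low conversion, attack at C6, or base-induced decomposition of the epoxide). The fallback replaces the SN2 opening by a Helferich-type substitution with neighbouring-group participation. It sets out from 24 and comes back at 32. Acid-catalysed hydrolysis of 24 (cat. HClO4, THF/H2O, 0 °C; water enters trans at C5) gives (5S,6R,7R,8S)-8-[(tert-butyldimethylsilyl)oxy]-5,6,7-trihydroxy-2-(2-phenylethyl)-5,6,7,8-tetrahydro-4H-chromen-4-one F10. Acetylation (Ac2O, pyridine, DMAP) gives (5S,6R,7R,8S)-8-[(tert-butyldimethylsilyl)oxy]-4-oxo-2-(2-phenylethyl)-5,6,7,8-tetrahydro-4H-chromene-5,6,7-triyl triacetate F11. Treatment with 31 and BF3·OEt2 (CH2Cl2, 4 Å sieves, −20 °C) ionises the 5-acetate, which sits on a vinylogous oxocarbenium position. The trans 6-acetate bridges as an acetoxonium ion and the phenol enters trans to it, as in aryl 1,2-trans-glycoside synthesis, giving (5S,6R,7R,8S)-5-{[7-(allyloxy)-4-oxo-2-(2-phenylethyl)-4H-chromen-6-yl]oxy}-8-[(tert-butyldimethylsilyl)oxy]-4-oxo-2-(2-phenylethyl)-5,6,7,8-tetrahydro-4H-chromene-6,7-diyl diacetate F12. Methanolysis (K2CO3, MeOH, 0 °C) then gives 32.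

Step 9 (asymmetric alkoxyallylboration of a sensitive, Lewis-basic pyranone aldehyde; risks are low enantio- or diastereoselectivity and damage during oxidative work-up). The fallback replaces it by an auxiliary-controlled boron glycolate aldol. It sets out from 14 and comes back at 21. (S)-4-Benzyl-1,3-oxazolidin-2-one is N-acylated (n-BuLi, (4-methoxybenzyloxy)acetyl chloride, THF, −78 °C) to (4S)-4-benzyl-3-{[(4-methoxybenzyl)oxy]acetyl}-1,3-oxazolidin-2-one F1. Its Z-boron enolate (Bu2BOTf, i-Pr2NEt, CH2Cl2, −78 → 0 °C) adds to 14 to give the Evans syn adduct (4S)-4-benzyl-3-{(2S,3S)-3-[3-ethenyl-4-oxo-6-(2-phenylethyl)-4H-pyran-2-yl]-3-hydroxy-2-[(4-methoxybenzyl)oxy]propanoyl}-1,3-oxazolidin-2-one F2, which has the same C7/C8 configuration as 17. Silylation (TBSOTf, 2,6-lutidine) gives (4S)-4-benzyl-3-{(2S,3S)-3-[(tert-butyldimethylsilyl)oxy]-3-[3-ethenyl-4-oxo-6-(2-phenylethyl)-4H-pyran-2-yl]-2-[(4-methoxybenzyl)oxy]propanoyl}-1,3-oxazolidin-2-one F3. Reductive removal of the auxiliary (NaBH4, THF/H2O, 0 °C) gives 2-{(1S,2R)-1-[(tert-butyldimethylsilyl)oxy]-3-hydroxy-2-[(4-methoxybenzyl)oxy]propyl}-3-ethenyl-6-(2-phenylethyl)-4H-pyran-4-one F4. Dess–Martin oxidation gives (2S,3S)-3-[(tert-butyldimethylsilyl)oxy]-3-[3-ethenyl-4-oxo-6-(2-phenylethyl)-4H-pyran-2-yl]-2-[(4-methoxybenzyl)oxy]propanal F5. Wittig methylenation (Ph3PCH3Br, KN(SiMe3)2, THF, −78 °C) gives 2-{(1S,2R)-1-[(tert-butyldimethylsilyl)oxy]-2-[(4-methoxybenzyl)oxy]but-3-en-1-yl}-3-ethenyl-6-(2-phenylethyl)-4H-pyran-4-one F6. DDQ (CH2Cl2/pH 7 buffer) removes the PMB group and gives 21; this path also avoids step 11.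

Step 11 (MOM cleavage in the presence of the TBS ether, an allylic C–O bond and a Lewis-basic pyranone). The fallback drops the silyl group and carries the free trans-diol through, as in arene dihydrodiol / diol-epoxide chemistry. It sets out from 17 and comes back at 33. Protic cleavage of the MOM ether (2 M HCl in MeOH, 40 °C) gives 2-[(1S,2R)-1,2-dihydroxybut-3-en-1-yl]-3-ethenyl-6-(2-phenylethyl)-4H-pyran-4-one F7. Ring-closing metathesis under the step 12 conditions gives (7R,8S)-7,8-dihydroxy-2-(2-phenylethyl)-7,8-dihydro-4H-chromen-4-one F8. mCPBA (buffered CH2Cl2, 0 °C), directed by the pseudo-equatorial allylic 7-OH, gives (5R,6S,7S,8S)-5,6-epoxy-7,8-dihydroxy-2-(2-phenylethyl)-5,6,7,8-tetrahydro-4H-chromen-4-one F9 (epoxide cis to 7-OH). Opening with 31 (Cs2CO3, DMF, 50 °C) gives 33 directly.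

**Further compounds**

F1 | step 9 | (4S)-4-benzyl-3-{[(4-methoxybenzyl)oxy]acetyl}-1,3-oxazolidin-2-one | COc1ccc(COCC(=O)N2[C@@H](Cc3ccccc3)COC2=O)cc1
F2 | step 9 | (4S)-4-benzyl-3-{(2S,3S)-3-[3-ethenyl-4-oxo-6-(2-phenylethyl)-4H-pyran-2-yl]-3-hydroxy-2-[(4-methoxybenzyl)oxy]propanoyl}-1,3-oxazolidin-2-one | O=C(N1[C@@H](Cc2ccccc2)COC1=O)[C@@H](OCc1ccc(OC)cc1)[C@H](O)c1oc(CCc2ccccc2)cc(=O)c1C=C
F3 | step 9 | (4S)-4-benzyl-3-{(2S,3S)-3-[(tert-butyldimethylsilyl)oxy]-3-[3-ethenyl-4-oxo-6-(2-phenylethyl)-4H-pyran-2-yl]-2-[(4-methoxybenzyl)oxy]propanoyl}-1,3-oxazolidin-2-one | O=C(N1[C@@H](Cc2ccccc2)COC1=O)[C@@H](OCc1ccc(OC)cc1)[C@H](O[Si](C)(C)C(C)(C)C)c1oc(CCc2ccccc2)cc(=O)c1C=C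
F4 | step 9 | 2-{(1S,2R)-1-[(tert-butyldimethylsilyl)oxy]-3-hydroxy-2-[(4-methoxybenzyl)oxy]propyl}-3-ethenyl-6-(2-phenylethyl)-4H-pyran-4-one | OC[C@@H](OCc1ccc(OC)cc1)[C@H](O[Si](C)(C)C(C)(C)C)c1oc(CCc2ccccc2)cc(=O)c1C=C
F5 | step 9 | (2S,3S)-3-[(tert-butyldimethylsilyl)oxy]-3-[3-ethenyl-4-oxo-6-(2-phenylethyl)-4H-pyran-2-yl]-2-[(4-methoxybenzyl)oxy]propanal | O=C[C@@H](OCc1ccc(OC)cc1)[C@H](O[Si](C)(C)C(C)(C)C)c1oc(CCc2ccccc2)cc(=O)c1C=C
F6 | step 9 | 2-{(1S,2R)-1-[(tert-butyldimethylsilyl)oxy]-2-[(4-methoxybenzyl)oxy]but-3-en-1-yl}-3-ethenyl-6-(2-phenylethyl)-4H-pyran-4-one | C=C[C@@H](OCc1ccc(OC)cc1)[C@H](O[Si](C)(C)C(C)(C)C)c1oc(CCc2ccccc2)cc(=O)c1C=C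
F7 | step 11 | 2-[(1S,2R)-1,2-dihydroxybut-3-en-1-yl]-3-ethenyl-6-(2-phenylethyl)-4H-pyran-4-one | O=c1cc(CCc2ccccc2)oc([C@@H](O)[C@H](O)C=C)c1C=C
F8 | step 11 | (7R,8S)-7,8-dihydroxy-2-(2-phenylethyl)-7,8-dihydro-4H-chromen-4-one | O=c1cc(CCc2ccccc2)oc2c1C=C[C@@H](O)[C@@H]2O
F9 | step 11 | (5R,6S,7S,8S)-5,6-epoxy-7,8-dihydroxy-2-(2-phenylethyl)-5,6,7,8-tetrahydro-4H-chromen-4-one | O=c1cc(CCc2ccccc2)oc2c1[C@H]3O[C@H]3[C@@H](O)[C@@H]2O
F10 | step 18 | (5S,6R,7R,8S)-8-[(tert-butyldimethylsilyl)oxy]-5,6,7-trihydroxy-2-(2-phenylethyl)-5,6,7,8-tetrahydro-4H-chromen-4-one | O=c1cc(CCc2ccccc2)oc2c1[C@H](O)[C@@H](O)[C@@H](O)[C@@H]2O[Si](C)(C)C(C)(C)C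
F11 | step 18 | (5S,6R,7R,8S)-8-[(tert-butyldimethylsilyl)oxy]-4-oxo-2-(2-phenylethyl)-5,6,7,8-tetrahydro-4H-chromene-5,6,7-triyl triacetate | O=c1cc(CCc2ccccc2)oc2c1[C@H](OC(C)=O)[C@@H](OC(C)=O)[C@@H](OC(C)=O)[C@@H]2O[Si](C)(C)C(C)(C)C
F12 | step 18 | (5S,6R,7R,8S)-5-{[7-(allyloxy)-4-oxo-2-(2-phenylethyl)-4H-chromen-6-yl]oxy}-8-[(tert-butyldimethylsilyl)oxy]-4-oxo-2-(2-phenylethyl)-5,6,7,8-tetrahydro-4H-chromene-6,7-diyl diacetate | O=c1cc(CCc2ccccc2)oc2c1[C@H](Oc1cc3c(=O)cc(CCc4ccccc4)oc3cc1OCC=C)[C@@H](OC(C)=O)[C@@H](OC(C)=O)[C@@H]2O[Si](C)(C)C(C)(C)C
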